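A small charge of initiator, 2 mol% of the free monomer, has to catch free monomer that is leaving on its own.

    free monomer + initiator → living end + monomer in chains (k1 = 3.3 L mol⁻¹ min⁻¹)
    free monomer + living end → monomer in chains + living end, rate k2*[living end]*[free monomer] (k2 = 2.3 L mol⁻¹ min⁻¹)
    free monomer → uncatalysed product (k3 = 0.14 min⁻¹)
    initiator → spent initiator A (k4 = 0.017 min⁻¹)
    2 living end → dead end B (k5 = 3.2 L mol⁻¹ min⁻¹)

- alpha: free monomer 0.93 M; initiator 2 mol%; time 25 min
- eta: free monomer 0.30 M; initiator 2 mol%; time 25 min

- two of one species on the left: rate k times its square, two consumed each time
- the average divides the monomer in chains by the number of chains begun, living and dead together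
- run time (alpha): 25 min

* which of the two ends with the longer chains by the average number of monomer units in a chain (chains begun, living or dead) ("neither" if they lie within 10 %) (alpha / eta / neither)
* average number of monomer units in a chain (chains begun, living or dead) at the end, alpha
* average number of monomer units in a chain (chains begun, living or dead) at the end, eta

Two chemists dispute this. The first says that both flasks carry the same loading and each initiator begins one chain, so both end alike, at 50.0 units a chain: neither. The second says that free monomer runs on its own clock, a half-life of 5.0 min by step 3, and that living ends must compete with it.

Both accept one thing. Free monomer meets initiator within 0.326 min in alpha and 1.01 min in eta, each shorter than that half-life, so I count chains begun as the whole charge.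

My own reckoning takes the second side. Step 3 is a first-order loss of free monomer; step 2 is pseudo-first-order only while living end holds, and living end falls as it pairs off, so I take its opening value. The rate of step 2 over the rate of step 3 with every initiator a living end, k2 times the initiator charge over k3, is 0.306 in alpha and 0.0986 in eta; this opening selectivity factor I call the capture ratio. With the ratio held at that opening value, the fraction of the free monomer charge entering chains is the ratio over one plus the ratio: 23.4 % in alpha and 8.97 % in eta. Dividing by the loading gives 11.7 and 4.49 units. Living ends also pair off, with a first half-life by step 5 of 8.40 min in alpha and 26.0 min in eta, shorter in alpha. So I commit to alpha longer, and I expect my figures to come out high.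

The forecast takes the same side with lower numbers than mine: alpha longer, 9 (8.4 to 9.6) for alpha and 4.1 (3.8 to 4.5) for eta, on the ground that “threefold higher monomer feeds each living end faster”.

The simulation gives alpha longer, 8.85 against 4.18, both inside the forecast's ranges and far below 50.0. The equal-length view belongs to a flask with a capture ratio far above one and living ends that outlast the free monomer.

At 4.08 min in alpha, free monomer was going to uncatalysed product 4.7 times as fast as into chains by step 2, a capture ratio read there of 0.214 against the 0.306 reckoned from the charge, and at 25.0 min alpha held 17.6 % of its charge as monomer in chains against the reckoned 23.4 %. Carried to eta by the free monomer charge, the capture ratio becomes 0.0986, which gives 8.97 %, and eta holds 8.17 % as monomer in chains at 25.0 min.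

The rate constants belong to no real substance; the run is a simulation.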